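**Retrosynthetic overview** (germacranolide numbering: furanone = O, C10, C1(=O), C2, C3; alkene C4=C5; lactone C6–O, C7, C11(=C13), C12; ester on C8)
- Last ring: the ten-membered carbocycle (nine-membered oxa-bridged ring) is closed by ring-closing metathesis (RCM) at C4=C5; the C8 angelate is put on just before.
- C7–C8 bond and the C7/C8 centres: zinc Barbier union of a furanone acetaldehyde with an (R)-3-(bromomethyl)-5-vinylbutenolide; the butenolide becomes the α-methylene lactone.
- Furanone ring and quaternary C10: gold-catalysed heterocyclization with 1,2-methyl shift of an (R)-2-hydroxy-2-alkynyl ketone, the carbinol chirality being passed on to C10.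
- That ketone: asymmetric alkynylation of methyl pyruvate with 2-methylbut-1-en-3-yne, then one-pot Weinreb amide formation and addition of a masked acetaldehyde Grignard reagent.
- Butenolide ring and C6: enantioselective desymmetrizing RCM of achiral penta-1,4-dien-3-yl 2-(bromomethyl)acrylate (new). Ring order: furanone and butenolide separately, then the macrocycle.

Assumption: the enantiomer of the chiral ligand (step 1) and of the chiral ruthenium catalyst (step 5) that gives the stated configuration is picked after a first trial, and reagent 4 is bought as its THF solution.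

**Step 1**
Reactants: 1 2-methylbut-1-en-3-yne; 2 methyl pyruvate
Product: 3 methyl (2R)-2-hydroxy-2,5-dimethylhex-5-en-3-ynoate
Conditions: Zn(OTf)2 (20 mol%), (1S,2S)-2-(dimethylamino)-1-(4-nitrophenyl)-3-(tert-butyldimethylsilyloxy)propan-1-ol or its enantiomer (22 mol%), Et3N (30 mol%), toluene, 50 °C, sealed tube
Reagents that add atoms: none
Why: Catalytic asymmetric zinc-alkynylide addition to an α-keto ester (Carreira/Jiang-type alkynylation), in which the zinc-chelated keto ester is attacked on one carbonyl face by the ligand-bound alkynylide so that the tertiary carbinol is set as (R), while the less electrophilic ester carbonyl is untouched.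

**Step 2**
Reactants: 3 methyl (2R)-2-hydroxy-2,5-dimethylhex-5-en-3-ynoate; 4 (1,3-dioxolan-2-ylmethyl)magnesium bromide
Product: 6 (3R)-1-(1,3-dioxolan-2-yl)-3-hydroxy-3,6-dimethylhept-6-en-4-yn-2-one, via Weinreb amide 5 (not isolated)
Conditions: MeNH(OMe)·HCl (1.6 equiv), i-PrMgCl (4.5 equiv), THF, −20 → 0 °C; then 4 (3 equiv, 0.5 M in THF), 0 → 23 °C; aq. NH4Cl
Reagents that add atoms: N,O-dimethylhydroxylamine hydrochloride, CNOC.Cl (atoms kept in 5 only)
Why: One-pot Weinreb ketone synthesis, in which MeN(OMe)MgCl turns the ester into amide 5 and its magnesium chelate takes up one equivalent of Grignard reagent 4 and releases the ketone only on work-up, so there is no double addition and the carbinol centre is not touched.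

**Step 3**
Reactants: 6 (3R)-1-(1,3-dioxolan-2-yl)-3-hydroxy-3,6-dimethylhept-6-en-4-yn-2-one
Product: 8 2-[(2R)-2-methyl-3-oxo-5-(prop-1-en-2-yl)-2,3-dihydrofuran-2-yl]acetaldehyde, via furanone acetal 7 (not isolated)
Conditions: AuCl3 (5 mol%), CH2Cl2, 23 → 38 °C; then 1 M aq. HCl, THF, 23–40 °C
Reagents that add atoms: water, O
Why: Gold-catalysed heterocyclization/1,2-migration of a 2-hydroxy-2-alkynyl ketone (cationic α-ketol-type 1,2-alkyl shift), in which the ketone oxygen closes 5-endo-dig onto the AuCl3-activated alkyne and the carbinol methyl group then shifts suprafacially to the adjacent oxocarbenium carbon as the C1 ketone forms, so the (R) carbinol configuration is relayed to quaternary C10 as (R); aqueous acid then cleaves the dioxolane.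

**Step 4**
Reactants: 9 penta-1,4-dien-3-ol; 10 2-(bromomethyl)prop-2-enoic acid
Product: 11 penta-1,4-dien-3-yl 2-(bromomethyl)prop-2-enoate
Conditions: DCC (1.1 equiv), DMAP (5 mol%), CH2Cl2, 0 °C
Reagents that add atoms: none
Why: Steglich esterification under mild, non-ionizing conditions that spare the allylic bromide and the bis-allylic carbinol; no stereocentre is formed.

**Step 5**
Reactants: 11 penta-1,4-dien-3-yl 2-(bromomethyl)prop-2-enoate
Product: 12 (5R)-3-(bromomethyl)-5-ethenylfuran-2(5H)-one
Conditions: RuCl2(L*)(=CH–C6H4-2-OiPr) (5 mol%; L* = (4R,5R)-1,3-bis(2-isopropylphenyl)-4,5-diphenylimidazolidin-2-ylidene or its enantiomer), ethene (1 atm), toluene (0.02 M), 40 °C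
Reagents that add atoms: none
Why: Proposed new method: enantioselective desymmetrizing RCM of a prochiral penta-1,4-dien-3-yl α-substituted acrylate with a chiral NHC–ruthenium alkylidene, in which the carbene forms reversibly on either enantiotopic vinyl group (exchange with ethene), closure onto the hindered, electron-poor 1,1-disubstituted acrylate is turnover-limiting, and the chiral NHC pocket therefore selects between two diastereomeric ruthenacyclobutanes that hold the nascent C6 centre inside the forming ring (Curtin–Hammett), closing the butenolide and setting C6 as (R); the closest known reaction types are Ru- and Mo-catalysed asymmetric RCM desymmetrization of achiral trienyl ethers and racemic RCM of allylic acrylates to butenolides.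

**Step 6**
Reactants: 8 2-[(2R)-2-methyl-3-oxo-5-(prop-1-en-2-yl)-2,3-dihydrofuran-2-yl]acetaldehyde; 12 (5R)-3-(bromomethyl)-5-ethenylfuran-2(5H)-one
Product: 14 (4R,5R)-5-ethenyl-4-{(1S)-1-hydroxy-2-[(2R)-2-methyl-3-oxo-5-(prop-1-en-2-yl)-2,3-dihydrofuran-2-yl]ethyl}-3-methylideneoxolan-2-one, via allylzinc bromide 13 (not isolated)
Conditions: Zn dust (3 equiv), THF/sat. aq. NH4Cl (2:1), 0 → 23 °C
Reagents that add atoms: zinc, [Zn] (kept in 13 only)
Why: Zinc Barbier allylation of an aldehyde with a 3-(bromomethyl)butenolide (SE2' attack at the ring β-carbon through a closed chair transition state), in which the aldehyde adds anti to the C6 vinyl group with its side chain equatorial, setting C7 as (R) (trans to C6) and C8 as (S) and unveiling the α-methylene lactone, while the vinylogous-ester carbonyl of the furanone does not react.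

**Step 7**
Reactants: 14 (4R,5R)-5-ethenyl-4-{(1S)-1-hydroxy-2-[(2R)-2-methyl-3-oxo-5-(prop-1-en-2-yl)-2,3-dihydrofuran-2-yl]ethyl}-3-methylideneoxolan-2-one; 15 angelic acid, (2Z)-2-methylbut-2-enoic acid
Product: 17 (1S)-1-[(2R,3R)-2-ethenyl-4-methylidene-5-oxooxolan-3-yl]-2-[(2R)-2-methyl-3-oxo-5-(prop-1-en-2-yl)-2,3-dihydrofuran-2-yl]ethyl (2Z)-2-methylbut-2-enoate, via mixed anhydride 16 (not isolated)
Conditions: 15, 2,4,6-trichlorobenzoyl chloride, Et3N, toluene, 23 °C, 2 h; then 14, toluene, 75 °C
Reagents that add atoms: 2,4,6-trichlorobenzoyl chloride, O=C(Cl)c1c(Cl)cc(Cl)cc1Cl (atoms kept in 16 only)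
Why: Yamaguchi-type mixed-anhydride esterification, in which the alcohol attacks the unhindered angeloyl carbonyl of 16 and not the 2,6-dichloro-shielded aroyl carbonyl, and leaving out DMAP and carbodiimide avoids Z-to-E isomerization to the tiglate; C8 keeps its configuration because its C–O bond is not broken.

**Step 8**
Reactants: 17 (1S)-1-[(2R,3R)-2-ethenyl-4-methylidene-5-oxooxolan-3-yl]-2-[(2R)-2-methyl-3-oxo-5-(prop-1-en-2-yl)-2,3-dihydrofuran-2-yl]ethyl (2Z)-2-methylbut-2-enoate
Product: 18 lychnopholide
Conditions: second-generation Hoveyda–Grubbs catalyst RuCl2(H2IMes)(=CH–C6H4-2-OiPr) (H2IMes = 1,3-dimesitylimidazolidin-2-ylidene; 20 mol% in portions), toluene (0.001 M), 100 °C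
Reagents that add atoms: none
Why: Ring-closing metathesis, in which the catalyst loads on the monosubstituted C6 vinyl group and closes onto the furanone isopropenyl group at high dilution to give the trisubstituted C4=C5 alkene, which the bridged ring can hold only as (Z), while the electron-poor exo-methylene lactone and the trisubstituted angelate alkene are poor metathesis partners and stay intact.

**Compound list**
1 | 2-methylbut-1-en-3-yne | C=C(C)C#C | starting material
2 | methyl pyruvate | CC(=O)C(=O)OC | starting material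
3 | methyl (2R)-2-hydroxy-2,5-dimethylhex-5-en-3-ynoate | C[C@@](O)(C#CC(C)=C)C(=O)OC | intermediate
4 | (1,3-dioxolan-2-ylmethyl)magnesium bromide | Br[Mg]CC1OCCO1 | starting material
5 | (2R)-2-hydroxy-N-methoxy-N,2,5-trimethylhex-5-en-3-ynamide (Weinreb amide, present as its magnesium alkoxide) | C[C@@](O)(C#CC(C)=C)C(=O)N(C)OC | intermediate
6 | (3R)-1-(1,3-dioxolan-2-yl)-3-hydroxy-3,6-dimethylhept-6-en-4-yn-2-one | C[C@@](O)(C#CC(C)=C)C(=O)CC1OCCO1 | intermediate
7 | (2R)-2-(1,3-dioxolan-2-ylmethyl)-2-methyl-5-(prop-1-en-2-yl)furan-3(2H)-one | C=C(C)C1=CC(=O)[C@@](C)(CC2OCCO2)O1 | intermediate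
8 | 2-[(2R)-2-methyl-3-oxo-5-(prop-1-en-2-yl)-2,3-dihydrofuran-2-yl]acetaldehyde | C=C(C)C1=CC(=O)[C@@](C)(CC=O)O1 | intermediate
9 | penta-1,4-dien-3-ol | C=CC(O)C=C | starting material
10 | 2-(bromomethyl)prop-2-enoic acid | C=C(CBr)C(=O)O | starting material
11 | penta-1,4-dien-3-yl 2-(bromomethyl)prop-2-enoate | C=CC(C=C)OC(=O)C(=C)CBr | intermediate
12 | (5R)-3-(bromomethyl)-5-ethenylfuran-2(5H)-one | BrCC1=C[C@@H](C=C)OC1=O | intermediate
13 | bromo{[(5R)-5-ethenyl-2-oxo-2,5-dihydrofuran-3-yl]methyl}zinc | Br[Zn]CC1=C[C@@H](C=C)OC1=O | intermediate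
14 | (4R,5R)-5-ethenyl-4-{(1S)-1-hydroxy-2-[(2R)-2-methyl-3-oxo-5-(prop-1-en-2-yl)-2,3-dihydrofuran-2-yl]ethyl}-3-methylideneoxolan-2-one | C=C1C(=O)O[C@H](C=C)[C@H]1[C@@H](O)C[C@@]2(C)OC(=CC2=O)C(C)=C | intermediate
15 | angelic acid, (2Z)-2-methylbut-2-enoic acid | C/C=C(/C)C(=O)O | starting material
16 | (2Z)-2-methylbut-2-enoic 2,4,6-trichlorobenzoic anhydride | C/C=C(/C)C(=O)OC(=O)c1c(Cl)cc(Cl)cc1Cl | intermediate
17 | (1S)-1-[(2R,3R)-2-ethenyl-4-methylidene-5-oxooxolan-3-yl]-2-[(2R)-2-methyl-3-oxo-5-(prop-1-en-2-yl)-2,3-dihydrofuran-2-yl]ethyl (2Z)-2-methylbut-2-enoate | C=C1C(=O)O[C@H](C=C)[C@H]1[C@@H](OC(=O)/C(C)=C\C)C[C@@]2(C)OC(=CC2=O)C(C)=C | intermediate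
18 | lychnopholide (6R,7R,8S,10R) | C=C1C(=O)O[C@@H]2/C=C(/C)C3=CC(=O)[C@@](C)(C[C@H](OC(=O)/C(C)=C\C)[C@@H]12)O3 | target

**Totals**
Total step count: 8. Longest linear sequence: 6 steps (1 → 2 → 3 → 6 → 7 → 8).

**Three steps most likely to fail**

Step 5 (the new enantioselective RCM). The risks are low enantioselectivity if carbene formation is not reversible, and slow closure onto the acrylate. The fallback sets out from 11 and comes back at 14. Ring closure of 11 with the achiral second-generation Hoveyda–Grubbs catalyst RuCl2(H2IMes)(=CH–C6H4-2-OiPr) (CH2Cl2, 40 °C) is known chemistry and gives 12 as the racemate, that is, together with (5S)-3-(bromomethyl)-5-ethenylfuran-2(5H)-one F1. The racemate is taken into the zinc Barbier reaction of step 6 with enantiopure 8. This gives 14 and the diastereomer (4S,5S)-5-ethenyl-4-{(1R)-1-hydroxy-2-[(2R)-2-methyl-3-oxo-5-(prop-1-en-2-yl)-2,3-dihydrofuran-2-yl]ethyl}-3-methylideneoxolan-2-one F2, which is removed by chromatography. Half of 8 is lost this way.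

Step 3 (heterocyclization/1,2-methyl shift). Methyl is a reluctant migrating group and the β-keto acetal is sensitive to Lewis acid. The fallback sets out from 6 and comes back at 7, which is hydrolysed to 8 as in step 3. N-Iodosuccinimide (CH2Cl2, 23 °C) triggers the same cyclization and 1,2-methyl shift through an iodonium ion without a metal. It gives (2R)-2-(1,3-dioxolan-2-ylmethyl)-4-iodo-2-methyl-5-(prop-1-en-2-yl)furan-3(2H)-one F3. The iodine is then removed with Pd(PPh3)4 (cat.), HCO2H and Et3N in DMF at 60 °C to give 7.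

Step 8 (macrocyclic RCM). The risks are ring strain, oligomerization, and a competing closure onto the angelate alkene to a seven-membered lactone. The fallback sets out from 14 and comes back at 18. The order of the last two operations is reversed: RCM of the free alcohol 14 under the step 8 conditions gives the C8 alcohol of the target (lychnopholide lacking the angeloyl group) F4. F4 is then acylated with mixed anhydride 16 under the step 7 conditions to give 18. This takes the angelate alkene and its bulk out of the ring-closing event.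

**Further compounds**
F1 | step 5 | (5S)-3-(bromomethyl)-5-ethenylfuran-2(5H)-one | BrCC1=C[C@H](C=C)OC1=O
F2 | step 5 | (4S,5S)-5-ethenyl-4-{(1R)-1-hydroxy-2-[(2R)-2-methyl-3-oxo-5-(prop-1-en-2-yl)-2,3-dihydrofuran-2-yl]ethyl}-3-methylideneoxolan-2-one | C=C1C(=O)O[C@@H](C=C)[C@@H]1[C@H](O)C[C@@]2(C)OC(=CC2=O)C(C)=C
F3 | step 3 | (2R)-2-(1,3-dioxolan-2-ylmethyl)-4-iodo-2-methyl-5-(prop-1-en-2-yl)furan-3(2H)-one | C=C(C)C1=C(I)C(=O)[C@@](C)(CC2OCCO2)O1
F4 | step 8 | 8-O-deangeloyl-lychnopholide (6R,7R,8S,10R) | C=C1C(=O)O[C@@H]2/C=C(/C)C3=CC(=O)[C@@](C)(C[C@H](O)[C@@H]12)O3
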